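**Retrosynthetic overview**
1. Numbering: ring A is C1 (butyryl), C2 (enol), C3 (bridge), C4 (enol), C5 (CMe2), C6 (C=O). Ring B is C1' (bridge), C2' (OH), C3' (Me), C4' (OMe), C5' (butyryl), C6' (OH). The plan rests on the oxygen pattern of ring B. Only the oxygen at C4', para to the bridge-bearing C1', is methylated, and C3' carries a methyl group. This is the pattern of a 4-methoxy-3-methyl-2-pyrone (lactone C=O = C2', ring O = oxygen of C6') whose C6 side chain supplies C1' and the bridge CH2.
2. Disconnection 1: the C5'–COPr bond (Friedel–Crafts) leads back to 5'-desbutyryl aspidin.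
3. Disconnection 2 (key): the C1'–C2' bond of ring B. The arene is an isomer of a pyrone in which ring A C3 is tied through CH2CH2 to pyrone C6.
4. Disconnection 3: the ring A C3–CH2 bond, made by reductive Knoevenagel alkylation of butyrylfilicinic acid with the pyron-6-ylacetaldehyde. This coupling tolerates the two acidic enols of ring A. The aldehyde comes from triacetic acid lactone by C3 methylation, O-methylation, side-chain hydroxymethylation and oxidation.
5. Ring order: the pyrone ring is bought. The ring A carbocycle is bought as phloroglucinol and dearomatised by gem-dimethylation. Carbocyclic ring B is formed last, out of the pyrone.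

Key step: step 9

Assumption: all ring A compounds are mobile enol tautomers and are drawn in the tautomer of the target SMILES. Aspidin has no stereocentre, so no stereocontrol is required.

**Step 1**
Reactants: 1 4-hydroxy-6-methyl-2H-pyran-2-one (triacetic acid lactone); 2 formaldehyde; 3 thiophenol
Product: 5 4-hydroxy-6-methyl-3-[(phenylsulfanyl)methyl]-2H-pyran-2-one, via 3-methylidenepyrandione 4 (not isolated)
Conditions: 37% aq. CH2O (1.2 equiv), PhSH (1.1 equiv), piperidine/AcOH (cat.), EtOH, 60 °C
Reagents that add atoms: formaldehyde (2), C=O; thiophenol (3), Sc1ccccc1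
Why: Knoevenagel condensation at the nucleophilic C3 of the hydroxypyrone gives methide 4, and thia-Michael capture by thiophenol should outrun addition of a second pyrone, which fixes the one-carbon unit at C3 (three-component thiomethylation of a cyclic 1,3-dicarbonyl compound).

**Step 2**
Reactants: 5 4-hydroxy-6-methyl-3-[(phenylsulfanyl)methyl]-2H-pyran-2-one
Product: 6 4-hydroxy-3,6-dimethyl-2H-pyran-2-one
Conditions: Raney Ni (W-2, excess), EtOH, reflux
Reagents that add atoms: none
Why: Reductive desulfurisation with Raney Ni cleaves both C–S bonds and turns CH2SPh into the methyl group that becomes the C3' methyl, under conditions that should leave the pyrone ring unreduced.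

**Step 3**
Reactants: 6 4-hydroxy-3,6-dimethyl-2H-pyran-2-one; 7 dimethyl sulfate
Product: 8 4-methoxy-3,6-dimethyl-2H-pyran-2-one
Conditions: Me2SO4 (1.1 equiv), K2CO3, acetone, reflux
Reagents that add atoms: dimethyl sulfate (7), COS(=O)(=O)OC
Why: Williamson-type O-alkylation of the vinylogous acid with a hard methylating agent takes place at the C4 oxygen and gives the 4-methoxy-2-pyrone, so the only methyl ether of ring B is placed before that ring exists; any 2-methoxy-4-pyrone isomer would be removed by chromatography.

**Step 4**
Reactants: 8 4-methoxy-3,6-dimethyl-2H-pyran-2-one; 2 formaldehyde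
Product: 10 6-(2-hydroxyethyl)-4-methoxy-3-methyl-2H-pyran-2-one, via lithium dienolate 9 (not isolated)
Conditions: LiN(iPr)2 (LDA, commercial solution, 1.1 equiv), THF, −78 °C; monomeric CH2O (gas from cracked paraformaldehyde), −78 → −40 °C; AcOH quench
Reagents that add atoms: formaldehyde (2), C=O
Why: With C3 blocked, the base removes a proton only from the C6 methyl group to give the vinylogous ester enolate 9, whose exocyclic carbon adds to formaldehyde (aldol addition), so the side chain now holds C1' and the bridge carbon.

**Step 5**
Reactants: 10 6-(2-hydroxyethyl)-4-methoxy-3-methyl-2H-pyran-2-one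
Product: 11 2-(4-methoxy-3-methyl-2-oxo-2H-pyran-6-yl)acetaldehyde
Conditions: Dess–Martin periodinane (1.2 equiv), CH2Cl2, 0 °C → rt; crude aldehyde used at once
Reagents that add atoms: none
Why: Dess–Martin oxidation of a primary alcohol stops at the aldehyde under mild non-aqueous conditions that spare the lactone and enol ether, and the enolisable aldehyde is not stored.

**Step 6**
Reactants: 12 phloroglucinol; 13 butyryl chloride
Product: 14 1-(2,4,6-trihydroxyphenyl)butan-1-one (phlorbutyrophenone)
Conditions: PrCOCl (1.0 equiv), AlCl3 (4 equiv), CH2Cl2/MeNO2, 0 → 40 °C; ice/HCl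
Reagents that add atoms: butyryl chloride (13), CCCC(=O)Cl
Why: Friedel–Crafts acylation of phloroglucinol, in which the first chelated acyl group deactivates the ring, so one equivalent of acid chloride should give the monoketone.

**Step 7**
Reactants: 14 phlorbutyrophenone; 15 iodomethane
Product: 17 butyrylfilicinic acid (2-butanoyl-3,5-dihydroxy-6,6-dimethylcyclohexa-2,4-dien-1-one), via 3-methylphlorbutyrophenone 16 (not isolated)
Conditions: NaOMe (3.5 equiv), MeI (2.5 equiv), MeOH, 0 °C → rt; HCl
Reagents that add atoms: iodomethane (15), CI
Why: Dearomatising C-methylation of the phloroglucinol polyanion, in which soft MeI alkylates a ring carbon to give 16 and then the same, now more electron-rich carbon again, forming the gem-dimethyl dienone; under- and over-methylated congeners are separated.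

**Step 8**
Reactants: 11 2-(4-methoxy-3-methyl-2-oxo-2H-pyran-6-yl)acetaldehyde; 17 butyrylfilicinic acid
Product: 19 2-butanoyl-3,5-dihydroxy-4-[2-(4-methoxy-3-methyl-2-oxo-2H-pyran-6-yl)ethyl]-6,6-dimethylcyclohexa-2,4-dien-1-one, via ring A alkylidene 18 (not isolated)
Conditions: L-proline (20 mol %), Hantzsch ester (diethyl 2,6-dimethyl-1,4-dihydropyridine-3,5-dicarboxylate, 1.1 equiv), CH2Cl2, rt
Reagents that add atoms: none
Why: Amine-catalysed Knoevenagel condensation at C3, the only C–H acidic ring carbon of 17, gives alkylidene 18, which the Hantzsch ester reduces by conjugate hydride transfer (three-component reductive alkylation of cyclic 1,3-diones); the weakly acidic medium leaves unharmed the two ring A enols that would quench a pyrone carbanion.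

**Step 9**
Reactants: 19 ring A–CH2CH2–methoxypyrone
Product: 22 5'-desbutyryl aspidin (2-butanoyl-4-[(2,6-dihydroxy-4-methoxy-3-methylphenyl)methyl]-3,5-dihydroxy-6,6-dimethylcyclohexa-2,4-dien-1-one), via ring-opened keto ester 20 (not isolated), via cyclohexenedione tautomer 21 (not isolated)
Conditions: NaOMe (10 equiv), dry degassed MeOH, Ar, sealed tube, 170–185 °C; then cold 1 M HCl to pH 2
Reagents that add atoms: none
Why: Methoxide adds to the lactone carbonyl C2' and releases the ring oxygen as the C6' enolate, giving keto ester 20 in which C2' and C5' are still cis on the C3'=C4' enol ether; the ketone enolate carbon C1' then attacks the ester carbonyl C2' in an intramolecular Claisen (Dieckmann-type) condensation, methoxide leaves, and dione 21 enolises to the arene. The closest known reaction is the alkoxide-induced isomerisation of 4-methoxy-6-methyl-2-pyrone into phloroglucinol monomethyl ether, which needs hot concentrated methoxide, hence the sealed tube. Ring B closes in a 6-(enolendo)-exo-trig mode and no stereocentre remains, because the transient C1' centre of 21 disappears on aromatisation. Site selectivity lies in the substrate: C3' is fully substituted, enolisation towards C5' is reversible and could close only a four-membered ring, so C1' onto C2' is the sole productive condensation and the phenoxide sink draws all equilibria forward. The ether position cannot move, since exchange at C4' with methoxide is degenerate, the ring oxygen ends as the C6' hydroxyl and the lactone carbonyl as the C2' hydroxyl. The large excess of base keeps ring A as its doubly deprotonated delocalised anion, which should disfavour attack on its carbonyls, retro-Michael loss of ring A from the C1' enolate and scrambling of the new methylene bridge.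

**Step 10**
Reactants: 22 5'-desbutyryl aspidin; 13 butyryl chloride
Product: 23 aspidin
Conditions: PrCOCl (2 equiv), AlCl3 (6 equiv), CH2Cl2/MeNO2, 0 °C → rt, short reaction time; ice/1 M HCl
Reagents that add atoms: butyryl chloride (13), CCCC(=O)Cl
Why: Friedel–Crafts acylation (with Fries shift in the flask of any aryl ester) occurs at C5', the only ring carbon that still bears hydrogen and one activated by three oxygen substituents, while ring A can only be O-acylated and such enol esters are cleaved again on aqueous work-up.

**Compound list**
1 | 4-hydroxy-6-methyl-2H-pyran-2-one (triacetic acid lactone) | Cc1cc(O)cc(=O)o1 | starting material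
2 | formaldehyde | C=O | starting material
3 | thiophenol | Sc1ccccc1 | starting material
4 | 6-methyl-3-methylidene-2H-pyran-2,4(3H)-dione (not isolated) | C=C1C(=O)C=C(C)OC1=O | intermediate
5 | 4-hydroxy-6-methyl-3-[(phenylsulfanyl)methyl]-2H-pyran-2-one | Cc1cc(O)c(CSc2ccccc2)c(=O)o1 | intermediate
6 | 4-hydroxy-3,6-dimethyl-2H-pyran-2-one | Cc1cc(O)c(C)c(=O)o1 | intermediate
7 | dimethyl sulfate | COS(=O)(=O)OC | starting material
8 | 4-methoxy-3,6-dimethyl-2H-pyran-2-one | COc1cc(C)oc(=O)c1C | intermediate
9 | lithium 4-methoxy-3-methyl-6-methylidene-6H-pyran-2-olate (not isolated) | [Li+].[O-]C1=C(C)C(OC)=CC(=C)O1 | intermediate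
10 | 6-(2-hydroxyethyl)-4-methoxy-3-methyl-2H-pyran-2-one | COc1cc(CCO)oc(=O)c1C | intermediate
11 | 2-(4-methoxy-3-methyl-2-oxo-2H-pyran-6-yl)acetaldehyde | COc1cc(CC=O)oc(=O)c1C | intermediate
12 | phloroglucinol | Oc1cc(O)cc(O)c1 | starting material
13 | butyryl chloride | CCCC(=O)Cl | starting material
14 | 1-(2,4,6-trihydroxyphenyl)butan-1-one | CCCC(=O)c1c(O)cc(O)cc1O | intermediate
15 | iodomethane | CI | starting material
16 | 1-(2,4,6-trihydroxy-3-methylphenyl)butan-1-one (not isolated) | CCCC(=O)c1c(O)cc(O)c(C)c1O | intermediate
17 | butyrylfilicinic acid | CCCC(=O)C1=C(O)C=C(O)C(C)(C)C1=O | intermediate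
18 | ring A C3 alkylidene, E/Z mixture (not isolated) | CCCC(=O)C1=C(O)C(=CCc2cc(OC)c(C)c(=O)o2)C(=O)C(C)(C)C1=O | intermediate
19 | key-step precursor, ring A–CH2CH2–(4-methoxy-3-methyl-2-pyron-6-yl) | CCCC(=O)C1=C(O)C(CCc2cc(OC)c(C)c(=O)o2)=C(O)C(C)(C)C1=O | intermediate
20 | methyl (E)-3-methoxy-2-methyl-5-oxo-7-(ring A C3-yl)hept-2-enoate (not isolated) | COC(=O)/C(C)=C(OC)\CC(=O)CCC1=C(O)C(C)(C)C(=O)C(C(=O)CCC)=C1O | intermediate
21 | diketo tautomer of ring B, racemic at the transient C1' centre (not isolated) | CCCC(=O)C1=C(O)C(CC2C(=O)CC(OC)=C(C)C2=O)=C(O)C(C)(C)C1=O | intermediate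
22 | 5'-desbutyryl aspidin | CCCC(=O)C1=C(O)C(Cc2c(O)c(C)c(OC)cc2O)=C(O)C(C)(C)C1=O | intermediate
23 | aspidin | CCCC(=O)C1=C(O)C(Cc2c(O)c(C)c(OC)c(C(=O)CCC)c2O)=C(O)C(C)(C)C1=O | target

**Total step count:** 10. **Longest linear sequence:** 8 (steps 1, 2, 3, 4, 5, 8, 9, 10).

**Steps most likely to fail**

Step 9.
- Enolisation towards the substituted carbon C1' is slow, so forcing conditions are needed.
- Under those conditions three processes may compete: retro-Michael loss of ring A from the C1' enolate, retro-Claisen loss of the ring A butyryl group, and base-induced scrambling of the new methylene bridge (rottlerone-type change).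
- The fallback sets out from 8 and 17 and comes back at 23, so step 10 is skipped as well.
- The same ring transformation (NaOMe, MeOH, sealed tube) is run on the simple pyrone 8, the case closest to the documented one. It gives 5-methoxy-4-methylbenzene-1,3-diol F1.
- Friedel–Crafts butyrylation of F1 with 13 and AlCl3 is expected to prefer the position para to a free hydroxyl. It gives 1-(4,6-dihydroxy-2-methoxy-3-methylphenyl)butan-1-one F2. The isomer acylated between the two hydroxyls is removed by chromatography.
- The only free ring carbon of F2 is C1'. It is joined to C3 of 17 with formaldehyde 2 in dilute aqueous KOH at rt (classical methylene bridging through the ring A methide). The two symmetrical dimers are separated.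

Step 10.
- The strong Lewis acid may cleave the methylene bridge by ipso attack (retro-Friedel–Crafts).
- It may also strip the C4' methyl ether by chelation next to the new ketone, or leave O-acylation unresolved.
- The fallback sets out from 22 and comes back at 23.
- It is a Houben–Hoesch reaction with butyronitrile, ZnCl2 and dry HCl in Et2O at 0 °C. The nitrilium electrophile attacks C5' under much milder acid and cannot O-acylate. It gives the C5' butanimidoyl derivative (ketimine) F3 as its hydrochloride.
- Hydrolysis of F3 in warm water gives the ketone.

Step 8.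
- The aldehyde may be lost by self-condensation and enolisation.
- A second ring A unit may add to the alkylidene before hydride transfer.
- The fallback sets out from 17 and 8 and comes back at 19, and it avoids the aldehyde altogether.
- Compound 17 is treated with premixed aqueous Me2NH and formaldehyde 2 in EtOH at 0 °C (Mannich reaction). This gives 3-[(dimethylamino)methyl]butyrylfilicinic acid F4.
- Iodomethane 15 converts F4 into the trimethylammonium iodide F5.
- F5 is added to at least three equivalents of lithium dienolate 9, made from 8 as in step 4, in THF at −78 → 0 °C.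
- Two equivalents act as base and release the ring A methide F6 by loss of the amine. The third adds through its exocyclic carbon (Mannich-base alkylation by elimination–addition). Acidic work-up gives 19, and reprotonated 8 is recovered.

**Further compounds**
F1 | step 9 | 5-methoxy-4-methylbenzene-1,3-diol | COc1cc(O)cc(O)c1C
F2 | step 9 | 1-(4,6-dihydroxy-2-methoxy-3-methylphenyl)butan-1-one | CCCC(=O)c1c(O)cc(O)c(C)c1OC
F3 | step 10 | C5' butanimidoyl derivative of 22 (ketimine, neutral form) | CCCC(=N)c1c(O)c(CC2=C(O)C(C)(C)C(=O)C(C(=O)CCC)=C2O)c(O)c(C)c1OC
F4 | step 8 | 3-[(dimethylamino)methyl]butyrylfilicinic acid | CCCC(=O)C1=C(O)C(CN(C)C)=C(O)C(C)(C)C1=O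
F5 | step 8 | trimethylammonium iodide of F4 | CCCC(=O)C1=C(O)C(C[N+](C)(C)C)=C(O)C(C)(C)C1=O.[I-]
F6 | step 8 | ring A C3 methide | CCCC(=O)C1=C(O)C(=C)C(=O)C(C)(C)C1=O
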